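**Retrosynthetic overview**
1. Ring C (the chroman pyran) is closed last, by C8a–O–C2 etherification of an open-chain (R)-2,3-diarylpropan-1-ol.
2. Key disconnection C3–C1': a racemic α-bromo ester (enolonium equivalent carrying ring A) is joined to a ring-B aryl Grignard by a stereoconvergent cobalt/bis(oxazoline) coupling that sets C3.
3. Ring-A fragment: 5-methoxyresorcinol → bis-TIPS ether → dibromide flanking OMe → two successive Br/Li exchanges (prenyl, then glycidate) → α-bromo ester.
4. Ring-B fragment: 4-bromoresorcinol → mono-TIPS ether → 1,1-dimethylpropargyl ether → Claisen/electrocyclisation to the 8-bromochromene.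
5. Ring order: rings A and B are bought as arenes; the dimethylchromene ring is formed first (on the fragment), ring C last.

Assumption: the target is the (3R)-isoflavan as drawn; the sense of induction of the bis(oxazoline) ligand in step 9 is not predicted here, so the ligand antipode that delivers (R) must be identified on the first run.

**Route**

Step 1
Reactants: 1 5-methoxyresorcinol
Product: 2 1-methoxy-3,5-bis(triisopropylsilyloxy)benzene
Conditions: TIPSCl (2.3 equiv), imidazole, DMF, rt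
Reagents that add atoms: triisopropylsilyl chloride, CC(C)[Si](Cl)(C(C)C)C(C)C
Why: Imidazole-promoted O-silylation masks both phenols with a bulky group that is inert to organolithiums and later shields the carbon between the two silyloxy groups.

Step 2
Reactants: 2 1-methoxy-3,5-bis(triisopropylsilyloxy)benzene
Product: 4 2,4-dibromo-3-methoxy-1,5-bis(triisopropylsilyloxy)benzene, via monobromide 3 (not isolated)
Conditions: NBS (2.05 equiv), MeCN, −20 → 0 °C
Reagents that add atoms: N-bromosuccinimide, BrN1C(=O)CCC1=O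
Why: Electrophilic aromatic bromination goes to the two equivalent positions ortho to OMe and para to a silyloxy group, because the third site lies between two bulky TIPS ethers.

Step 3
Reactants: 4 2,4-dibromo-3-methoxy-1,5-bis(triisopropylsilyloxy)benzene; 5 prenyl bromide
Product: 7 2-bromo-3-methoxy-4-(3-methylbut-2-en-1-yl)-1,5-bis(triisopropylsilyloxy)benzene, via aryllithium 6 (not isolated)
Conditions: n-BuLi (1.0 equiv), THF, −78 °C; then CuI (10 mol %), prenyl bromide, −78 → 0 °C
Reagents that add atoms: none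
Why: Bromine–lithium exchange on the symmetrical dibromide followed by copper-catalysed allylic alkylation at the primary carbon of prenyl bromide gives the prenylarene, and at −78 °C the ortho-lithio TIPS ether is trapped before retro-Brook silyl migration.

Step 4
Reactants: 7 2-bromo-3-methoxy-4-(3-methylbut-2-en-1-yl)-1,5-bis(triisopropylsilyloxy)benzene; 8 methyl (±)-glycidate
Product: 11 methyl (±)-2-hydroxy-3-[2-methoxy-3-(3-methylbut-2-en-1-yl)-4,6-bis(triisopropylsilyloxy)phenyl]propanoate, via aryllithium 9 (not isolated), via arylmagnesium bromide 10 (not isolated)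
Conditions: n-BuLi, THF, −78 °C; MgBr2·OEt2; then CuI (10 mol %), methyl glycidate, −40 → 0 °C; aq. NH4Cl
Reagents that add atoms: none
Why: Fast bromine–lithium exchange (faster than deprotonation of the prenyl CH2), transmetalation to magnesium and CuI-catalysed epoxide opening at the unsubstituted CH2 of the glycidate install the three-carbon chain as a racemic α-hydroxy ester.

Step 5
Reactants: 11 methyl (±)-2-hydroxy-3-[2-methoxy-3-(3-methylbut-2-en-1-yl)-4,6-bis(triisopropylsilyloxy)phenyl]propanoate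
Product: 12 methyl (±)-2-bromo-3-[2-methoxy-3-(3-methylbut-2-en-1-yl)-4,6-bis(triisopropylsilyloxy)phenyl]propanoate
Conditions: CBr4, PPh3, CH2Cl2, 0 °C → rt
Reagents that add atoms: carbon tetrabromide, BrC(Br)(Br)Br
Why: The Appel reaction turns the α-hydroxy ester into the α-bromo ester (the enolonium equivalent) under neutral conditions, and its configuration is irrelevant because step 9 is stereoconvergent.

Step 6
Reactants: 13 4-bromoresorcinol
Product: 14 2-bromo-5-(triisopropylsilyloxy)phenol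
Conditions: TIPSCl (1.0 equiv), imidazole, CH2Cl2, 0 °C
Reagents that add atoms: triisopropylsilyl chloride, CC(C)[Si](Cl)(C(C)C)C(C)C
Why: Sterically controlled mono-O-silylation takes the hydroxyl para to bromine and leaves the hydroxyl flanked by bromine free (minor isomer and bis-ether removed by chromatography).

Step 7
Reactants: 14 2-bromo-5-(triisopropylsilyloxy)phenol; 15 3-chloro-3-methylbut-1-yne
Product: 16 triisopropyl{4-bromo-3-[(2-methylbut-3-yn-2-yl)oxy]phenoxy}silane
Conditions: DBU, CuCl2·2H2O (1 mol %), MeCN, 0 °C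
Reagents that add atoms: none
Why: Copper-catalysed O-propargylation of phenols with a tertiary propargylic chloride gives the hindered aryl 1,1-dimethylpropargyl ether without C-alkylation.

Step 8
Reactants: 16 triisopropyl{4-bromo-3-[(2-methylbut-3-yn-2-yl)oxy]phenoxy}silane
Product: 19 8-bromo-2,2-dimethyl-5-(triisopropylsilyloxy)-2H-chromene, via allenylphenol 17 (not isolated), via ortho-quinone methide 18 (not isolated)
Conditions: N,N-diethylaniline, 190 °C
Reagents that add atoms: none
Why: The aromatic propargyl Claisen rearrangement can only reach the one free ortho carbon (the other carries Br), and the [1,5]-H shift and oxa-6π electrocyclisation that follow give the chromene with the required regiochemistry.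

Step 9
Reactants: 12 methyl (±)-2-bromo-3-[2-methoxy-3-(3-methylbut-2-en-1-yl)-4,6-bis(triisopropylsilyloxy)phenyl]propanoate; 19 8-bromo-2,2-dimethyl-5-(triisopropylsilyloxy)-2H-chromene
Product: 21 methyl (R)-2-[2,2-dimethyl-5-(triisopropylsilyloxy)-2H-chromen-8-yl]-3-[2-methoxy-3-(3-methylbut-2-en-1-yl)-4,6-bis(triisopropylsilyloxy)phenyl]propanoate, via chromenylmagnesium bromide 20 (not isolated)
Conditions: 19 (1.6 equiv), Mg turnings, THF, 40 °C; then added over 2 h to 12, CoI2 (10 mol %), 2,2'-isopropylidenebis(4-benzyl-2-oxazoline) (12 mol %, antipode giving R), THF, −80 °C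
Reagents that add atoms: none
Why: In this cobalt–bis(oxazoline)-catalysed stereoconvergent Kumada arylation of a racemic α-bromo ester, both enantiomers of 12 give the same planar α-ester radical, which recombines with the chiral aryl–cobalt species so that the ligand alone sets C3 as R while joining the α-carbonyl carbon to the electron-rich aryl carbon.

Step 10
Reactants: 21 methyl (R)-2-[2,2-dimethyl-5-(triisopropylsilyloxy)-2H-chromen-8-yl]-3-[2-methoxy-3-(3-methylbut-2-en-1-yl)-4,6-bis(triisopropylsilyloxy)phenyl]propanoate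
Product: 22 (R)-2-[2,2-dimethyl-5-(triisopropylsilyloxy)-2H-chromen-8-yl]-3-[2-methoxy-3-(3-methylbut-2-en-1-yl)-4,6-bis(triisopropylsilyloxy)phenyl]propan-1-ol
Conditions: LiAlH4, THF, 0 °C; H2O/NaOH work-up
Reagents that add atoms: none
Why: Hydride reduction of the ester to the primary alcohol is much faster than enolisation at 0 °C, so the α-aryl stereocentre is kept, and aryl TIPS ethers and both alkenes are inert.

Step 11
Reactants: 22 (R)-2-[2,2-dimethyl-5-(triisopropylsilyloxy)-2H-chromen-8-yl]-3-[2-methoxy-3-(3-methylbut-2-en-1-yl)-4,6-bis(triisopropylsilyloxy)phenyl]propan-1-ol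
Product: 24 (R)-8-[7-hydroxy-5-methoxy-6-(3-methylbut-2-en-1-yl)chroman-3-yl]-2,2-dimethyl-2H-chromen-5-ol (CNP0119857.1), via mesylate 23 (not isolated)
Conditions: MsCl, Et3N, THF, 0 °C; then TBAF (5 equiv), THF (0.01 M), 0 °C → rt
Reagents that add atoms: none
Why: After mesylation, fluoride cleaves the three aryl silyl ethers and the phenoxide ortho to the side chain closes ring C by intramolecular Williamson etherification (6-exo-tet) at the primary carbon, which leaves the C3 stereocentre untouched and avoids any acid near the prenyl phenol.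

**Compound list**
1 | 5-methoxyresorcinol | COc1cc(O)cc(O)c1 | starting material
2 | 1-methoxy-3,5-bis(triisopropylsilyloxy)benzene | COc1cc(O[Si](C(C)C)(C(C)C)C(C)C)cc(O[Si](C(C)C)(C(C)C)C(C)C)c1 | intermediate
3 | 2-bromo-1-methoxy-3,5-bis(triisopropylsilyloxy)benzene (monobromide, not isolated) | COc1cc(O[Si](C(C)C)(C(C)C)C(C)C)cc(O[Si](C(C)C)(C(C)C)C(C)C)c1Br | intermediate
4 | 2,4-dibromo-3-methoxy-1,5-bis(triisopropylsilyloxy)benzene | COc1c(Br)c(O[Si](C(C)C)(C(C)C)C(C)C)cc(O[Si](C(C)C)(C(C)C)C(C)C)c1Br | intermediate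
5 | prenyl bromide (1-bromo-3-methylbut-2-ene) | CC(C)=CCBr | starting material
6 | [3-bromo-2-methoxy-4,6-bis(triisopropylsilyloxy)phenyl]lithium (not isolated) | COc1c([Li])c(O[Si](C(C)C)(C(C)C)C(C)C)cc(O[Si](C(C)C)(C(C)C)C(C)C)c1Br | intermediate
7 | 2-bromo-3-methoxy-4-(3-methylbut-2-en-1-yl)-1,5-bis(triisopropylsilyloxy)benzene | COc1c(CC=C(C)C)c(O[Si](C(C)C)(C(C)C)C(C)C)cc(O[Si](C(C)C)(C(C)C)C(C)C)c1Br | intermediate
8 | methyl (±)-glycidate (methyl oxirane-2-carboxylate) | COC(=O)C1CO1 | starting material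
9 | [2-methoxy-3-(3-methylbut-2-en-1-yl)-4,6-bis(triisopropylsilyloxy)phenyl]lithium (not isolated) | COc1c(CC=C(C)C)c(O[Si](C(C)C)(C(C)C)C(C)C)cc(O[Si](C(C)C)(C(C)C)C(C)C)c1[Li] | intermediate
10 | [2-methoxy-3-(3-methylbut-2-en-1-yl)-4,6-bis(triisopropylsilyloxy)phenyl]magnesium bromide (not isolated) | COc1c(CC=C(C)C)c(O[Si](C(C)C)(C(C)C)C(C)C)cc(O[Si](C(C)C)(C(C)C)C(C)C)c1[Mg]Br | intermediate
11 | methyl (±)-2-hydroxy-3-[2-methoxy-3-(3-methylbut-2-en-1-yl)-4,6-bis(triisopropylsilyloxy)phenyl]propanoate | COc1c(CC=C(C)C)c(O[Si](C(C)C)(C(C)C)C(C)C)cc(O[Si](C(C)C)(C(C)C)C(C)C)c1CC(O)C(=O)OC | intermediate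
12 | methyl (±)-2-bromo-3-[2-methoxy-3-(3-methylbut-2-en-1-yl)-4,6-bis(triisopropylsilyloxy)phenyl]propanoate | COc1c(CC=C(C)C)c(O[Si](C(C)C)(C(C)C)C(C)C)cc(O[Si](C(C)C)(C(C)C)C(C)C)c1CC(Br)C(=O)OC | intermediate
13 | 4-bromoresorcinol | Oc1ccc(Br)c(O)c1 | starting material
14 | 2-bromo-5-(triisopropylsilyloxy)phenol | CC(C)[Si](Oc1ccc(Br)c(O)c1)(C(C)C)C(C)C | intermediate
15 | 3-chloro-3-methylbut-1-yne | CC(C)(Cl)C#C | starting material
16 | triisopropyl{4-bromo-3-[(2-methylbut-3-yn-2-yl)oxy]phenoxy}silane | CC(C)[Si](Oc1ccc(Br)c(OC(C)(C)C#C)c1)(C(C)C)C(C)C | intermediate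
17 | 6-bromo-2-(3-methylbuta-1,2-dien-1-yl)-3-(triisopropylsilyloxy)phenol (allenylphenol, not isolated) | CC(C)=C=Cc1c(O)c(Br)ccc1O[Si](C(C)C)(C(C)C)C(C)C | intermediate
18 | 2-bromo-6-(3-methylbut-2-en-1-ylidene)-5-(triisopropylsilyloxy)cyclohexa-2,4-dien-1-one (ortho-quinone methide, not isolated) | CC(C)=CC=C1C(=O)C(Br)=CC=C1O[Si](C(C)C)(C(C)C)C(C)C | intermediate
19 | 8-bromo-2,2-dimethyl-5-(triisopropylsilyloxy)-2H-chromene | CC1(C)C=Cc2c(O[Si](C(C)C)(C(C)C)C(C)C)ccc(Br)c2O1 | intermediate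
20 | [2,2-dimethyl-5-(triisopropylsilyloxy)-2H-chromen-8-yl]magnesium bromide (not isolated) | CC1(C)C=Cc2c(O[Si](C(C)C)(C(C)C)C(C)C)ccc([Mg]Br)c2O1 | intermediate
21 | methyl (R)-2-[2,2-dimethyl-5-(triisopropylsilyloxy)-2H-chromen-8-yl]-3-[2-methoxy-3-(3-methylbut-2-en-1-yl)-4,6-bis(triisopropylsilyloxy)phenyl]propanoate | COc1c(CC=C(C)C)c(O[Si](C(C)C)(C(C)C)C(C)C)cc(O[Si](C(C)C)(C(C)C)C(C)C)c1C[C@H](c1ccc(O[Si](C(C)C)(C(C)C)C(C)C)c2c1OC(C)(C)C=C2)C(=O)OC | intermediate
22 | (R)-2-[2,2-dimethyl-5-(triisopropylsilyloxy)-2H-chromen-8-yl]-3-[2-methoxy-3-(3-methylbut-2-en-1-yl)-4,6-bis(triisopropylsilyloxy)phenyl]propan-1-ol | COc1c(CC=C(C)C)c(O[Si](C(C)C)(C(C)C)C(C)C)cc(O[Si](C(C)C)(C(C)C)C(C)C)c1C[C@H](c1ccc(O[Si](C(C)C)(C(C)C)C(C)C)c2c1OC(C)(C)C=C2)CO | intermediate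
23 | (R)-2-[2,2-dimethyl-5-(triisopropylsilyloxy)-2H-chromen-8-yl]-3-[2-methoxy-3-(3-methylbut-2-en-1-yl)-4,6-bis(triisopropylsilyloxy)phenyl]propyl methanesulfonate (not isolated) | COc1c(CC=C(C)C)c(O[Si](C(C)C)(C(C)C)C(C)C)cc(O[Si](C(C)C)(C(C)C)C(C)C)c1C[C@H](c1ccc(O[Si](C(C)C)(C(C)C)C(C)C)c2c1OC(C)(C)C=C2)COS(C)(=O)=O | intermediate
24 | (R)-8-[7-hydroxy-5-methoxy-6-(3-methylbut-2-en-1-yl)chroman-3-yl]-2,2-dimethyl-2H-chromen-5-ol (CNP0119857.1) | COc1c(CC=C(C)C)c(O)cc2c1C[C@H](c1ccc(O)c3c1OC(C)(C)C=C3)CO2 | target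

**Totals**
Total steps: 11 (steps 1–5 ring-A fragment, steps 6–8 ring-B fragment, steps 9–11 union and endgame).
Longest linear sequence: 8 steps (1, 2, 3, 4, 5, 9, 10, 11) from 5-methoxyresorcinol.

**Three steps most likely to fail, with fallbacks**

Step 9 (key coupling). The known cobalt/bis(oxazoline) arylations use simpler α-bromo esters and unhindered aryl Grignards. Here the Grignard carries an ortho ether oxygen and the ester a bulky 2,6-disubstituted β-aryl group, so yield and ee may both drop. Fallback: give up catalyst control and obtain the stereocentre by resolution. Setting out from 12, couple with Grignard 20 under achiral conditions (CoI2, TMEDA, THF, −40 °C) to the racemic ester methyl (±)-2-[2,2-dimethyl-5-(triisopropylsilyloxy)-2H-chromen-8-yl]-3-[2-methoxy-3-(3-methylbut-2-en-1-yl)-4,6-bis(triisopropylsilyloxy)phenyl]propanoate F4. Reduce it with LiAlH4 to the racemic alcohol (±)-2-[2,2-dimethyl-5-(triisopropylsilyloxy)-2H-chromen-8-yl]-3-[2-methoxy-3-(3-methylbut-2-en-1-yl)-4,6-bis(triisopropylsilyloxy)phenyl]propan-1-ol F5, and separate the enantiomers by preparative chromatography on a chiral stationary phase. The (R)-enantiomer is 22, where the route is rejoined.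

Step 4 (glycidate opening). The aryl Grignard is flanked by OMe and OTIPS and may open the epoxide sluggishly or attack the ester instead. Fallback: build the chain by carbonyl olefination rather than epoxide opening. Setting out from 7, Br/Li exchange (n-BuLi, −78 °C) and DMF give the aldehyde 2-methoxy-3-(3-methylbut-2-en-1-yl)-4,6-bis(triisopropylsilyloxy)benzaldehyde F1. Horner–Wadsworth–Emmons reaction with trimethyl phosphonoacetate/NaH gives the cinnamate methyl (E)-3-[2-methoxy-3-(3-methylbut-2-en-1-yl)-4,6-bis(triisopropylsilyloxy)phenyl]prop-2-enoate F2. Conjugate reduction with catalytic [(Ph3P)CuH]6 and polymethylhydrosiloxane, which spares the prenyl alkene, gives the saturated ester methyl 3-[2-methoxy-3-(3-methylbut-2-en-1-yl)-4,6-bis(triisopropylsilyloxy)phenyl]propanoate F3. Enolate bromination (LiN(SiMe3)2, then CBr4, −78 °C) then rejoins the route at 12.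

Step 11 (one-pot mesylation and fluoride cyclisation). Fluoride frees all three phenoxides at once, so the ring-B para-phenoxide could attack the mesylate through aryl participation (spirodienone), and elimination or intermolecular O-alkylation could also compete with ring closure. Fallback: close the ring on the neutral polyphenol by redox condensation. Setting out from 22, TBAF buffered with AcOH removes the silyl groups to give the tetraol (R)-8-[1-hydroxy-3-(2,4-dihydroxy-6-methoxy-5-(3-methylbut-2-en-1-yl)phenyl)propan-2-yl]-2,2-dimethyl-2H-chromen-5-ol F6. Mitsunobu etherification (PPh3, DIAD, THF, 0 °C, high dilution) then activates only the primary alcohol, and the sole phenol able to form a six-membered ring closes ring C, arriving at 24.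

**Further compounds**
F1 | step 4 | 2-methoxy-3-(3-methylbut-2-en-1-yl)-4,6-bis(triisopropylsilyloxy)benzaldehyde | COc1c(CC=C(C)C)c(O[Si](C(C)C)(C(C)C)C(C)C)cc(O[Si](C(C)C)(C(C)C)C(C)C)c1C=O
F2 | step 4 | methyl (E)-3-[2-methoxy-3-(3-methylbut-2-en-1-yl)-4,6-bis(triisopropylsilyloxy)phenyl]prop-2-enoate | COC(=O)/C=C/c1c(OC)c(CC=C(C)C)c(O[Si](C(C)C)(C(C)C)C(C)C)cc1O[Si](C(C)C)(C(C)C)C(C)C
F3 | step 4 | methyl 3-[2-methoxy-3-(3-methylbut-2-en-1-yl)-4,6-bis(triisopropylsilyloxy)phenyl]propanoate | COC(=O)CCc1c(OC)c(CC=C(C)C)c(O[Si](C(C)C)(C(C)C)C(C)C)cc1O[Si](C(C)C)(C(C)C)C(C)C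
F4 | step 9 | methyl (±)-2-[2,2-dimethyl-5-(triisopropylsilyloxy)-2H-chromen-8-yl]-3-[2-methoxy-3-(3-methylbut-2-en-1-yl)-4,6-bis(triisopropylsilyloxy)phenyl]propanoate | COc1c(CC=C(C)C)c(O[Si](C(C)C)(C(C)C)C(C)C)cc(O[Si](C(C)C)(C(C)C)C(C)C)c1CC(c1ccc(O[Si](C(C)C)(C(C)C)C(C)C)c2c1OC(C)(C)C=C2)C(=O)OC
F5 | step 9 | (±)-2-[2,2-dimethyl-5-(triisopropylsilyloxy)-2H-chromen-8-yl]-3-[2-methoxy-3-(3-methylbut-2-en-1-yl)-4,6-bis(triisopropylsilyloxy)phenyl]propan-1-ol | COc1c(CC=C(C)C)c(O[Si](C(C)C)(C(C)C)C(C)C)cc(O[Si](C(C)C)(C(C)C)C(C)C)c1CC(c1ccc(O[Si](C(C)C)(C(C)C)C(C)C)c2c1OC(C)(C)C=C2)CO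
F6 | step 11 | (R)-8-[1-hydroxy-3-(2,4-dihydroxy-6-methoxy-5-(3-methylbut-2-en-1-yl)phenyl)propan-2-yl]-2,2-dimethyl-2H-chromen-5-ol | COc1c(CC=C(C)C)c(O)cc(O)c1C[C@H](c1ccc(O)c2c1OC(C)(C)C=C2)CO
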